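**Retrosynthetic overview**
1. The target (albaspidin AB) is two acylfilicinic acid rings joined by a CH2 bridge. The bridge C–C bond to the butyryl ring is disconnected as an intermolecular Michael addition of butyrylfilicinic acid 8 to the methylidene trione 10.
2. 10 is released in the flask from the Mannich base 9, which comes from Mannich aminomethylation of acetylfilicinic acid 3.
3. 3 and 8 come from dearomatising gem-C-dimethylation of the acylphloroglucinols 1 and 6; 6 comes from phloroglucinol 4 and butanoyl chloride 5 (Friedel–Crafts).
4. No ring is built: both six-membered rings start as phloroglucinol rings and are dearomatised (acetyl ring in step 1, butyryl ring in step 3) before they are joined in step 5.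

Assumption: the target SMILES has no stereocentre (both quaternary carbons carry two methyl groups), so the compound is achiral and "single enantiomer" needs no stereocontrol; all enol tautomers are drawn to match the target SMILES.

**Step 1**
Reactants: 1 2,4,6-trihydroxyacetophenone (phloroacetophenone)
Product: 3 acetylfilicinic acid (2-acetyl-3,5-dihydroxy-6,6-dimethylcyclohexa-2,4-dien-1-one), via 3-methylphloroacetophenone 2 (not isolated)
Conditions: NaOMe (3.2 equiv), MeI (2.3 equiv), MeOH, 0 °C → rt, 12 h; then 1 M HCl; chromatography/crystallisation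
Reagents that add atoms: iodomethane, CI
Why: C-alkylation of the phloroglucinolate (dearomative gem-dimethylation): after the first methyl enters, that ring carbon is the most nucleophilic, so the second MeI adds at the same carbon and the resulting stabilised vinylogous-acid anion resists further methylation with limited MeI; no stereocentre is formed.

**Step 2**
Reactants: 4 phloroglucinol (benzene-1,3,5-triol, anhydrous); 5 butanoyl chloride
Product: 6 phlorobutyrophenone (1-(2,4,6-trihydroxyphenyl)butan-1-one)
Conditions: AlCl3 (3.5 equiv), CH2Cl2/MeNO2, 0 → 40 °C; then ice/1 M HCl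
Reagents that add atoms: none
Why: Friedel–Crafts C-acylation of the very electron-rich triol stops at the mono-ketone because the chelated acyl group deactivates the ring.

**Step 3**
Reactants: 6 phlorobutyrophenone
Product: 8 butyrylfilicinic acid (2-butanoyl-3,5-dihydroxy-6,6-dimethylcyclohexa-2,4-dien-1-one), via 3-methylphlorobutyrophenone 7 (not isolated)
Conditions: NaOMe (3.2 equiv), MeI (2.3 equiv), MeOH, 0 °C → rt, 12 h; then 1 M HCl; chromatography
Reagents that add atoms: iodomethane, CI
Why: the same dearomative gem-C-dimethylation of a phloroglucinolate as in step 1; no stereocentre is formed.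

**Step 4**
Reactants: 3 acetylfilicinic acid
Product: 9 Mannich base, 2-acetyl-4-[(dimethylamino)methyl]-3,5-dihydroxy-6,6-dimethylcyclohexa-2,4-dien-1-one (obtained as the inner salt)
Conditions: CH2(NMe2)2 (1.5 equiv), CH2Cl2, 0 °C → rt, 1 h, 3 added slowly to the aminal; evaporate, triturate with Et2O; use at once
Reagents that add atoms: bis(dimethylamino)methane, CN(C)CN(C)C
Why: Mannich reaction: the acidic enol activates the aminal and is aminomethylated at its only free ring carbon, while the excess aminal keeps free 3 from forming the symmetric dimer.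

**Step 5**
Reactants: 9 Mannich base; 8 butyrylfilicinic acid (1.5 equiv)
Product: 11 albaspidin AB (2-acetyl-4-[(3-butanoyl-2,6-dihydroxy-5,5-dimethyl-4-oxocyclohexa-2,6-dien-1-yl)methyl]-3,5-dihydroxy-6,6-dimethylcyclohexa-2,4-dien-1-one), via methylidene trione 10 (not isolated)
Conditions: 9 in AcOH added over 2 h to 8 in 1,4-dioxane, 70 °C, N2; then EtOAc/1 M HCl wash; SiO2 (hexane/EtOAc, 1% AcOH), recrystallise; recover excess 8
Reagents that add atoms: none
Why: acid-buffered loss of dimethylamine from the Mannich base gives the strongly electrophilic methylidene trione, which is trapped by intermolecular Michael addition of the free ring carbon of 8; the AcOH buffer and absence of free base suppress methylene-bridge scrambling, and no stereocentre is formed.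

**Compound list**
1 | 2,4,6-trihydroxyacetophenone | CC(=O)c1c(O)cc(O)cc1O | starting material
2 | 1-(2,4,6-trihydroxy-3-methylphenyl)ethan-1-one (3-methylphloroacetophenone) | CC(=O)c1c(O)cc(O)c(C)c1O | intermediate
3 | acetylfilicinic acid, 2-acetyl-3,5-dihydroxy-6,6-dimethylcyclohexa-2,4-dien-1-one | CC(=O)C1=C(O)C=C(O)C(C)(C)C1=O | intermediate
4 | phloroglucinol | Oc1cc(O)cc(O)c1 | starting material
5 | butanoyl chloride | CCCC(=O)Cl | starting material
6 | 1-(2,4,6-trihydroxyphenyl)butan-1-one (phlorobutyrophenone) | CCCC(=O)c1c(O)cc(O)cc1O | intermediate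
7 | 1-(2,4,6-trihydroxy-3-methylphenyl)butan-1-one (3-methylphlorobutyrophenone) | CCCC(=O)c1c(O)cc(O)c(C)c1O | intermediate
8 | butyrylfilicinic acid, 2-butanoyl-3,5-dihydroxy-6,6-dimethylcyclohexa-2,4-dien-1-one | CCCC(=O)C1=C(O)C=C(O)C(C)(C)C1=O | intermediate
9 | 2-acetyl-4-[(dimethylamino)methyl]-3,5-dihydroxy-6,6-dimethylcyclohexa-2,4-dien-1-one (Mannich base) | CC(=O)C1=C(O)C(CN(C)C)=C(O)C(C)(C)C1=O | intermediate
10 | 2-acetyl-3-hydroxy-6,6-dimethyl-4-methylidenecyclohex-2-ene-1,5-dione (methylidene trione) | CC(=O)C1=C(O)C(=C)C(=O)C(C)(C)C1=O | intermediate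
11 | albaspidin AB (achiral) | CCCC(=O)C1=C(O)C(CC2=C(O)C(C)(C)C(=O)C(C(C)=O)=C2O)=C(O)C(C)(C)C1=O | target

**Totals**
Total steps: 5. Longest linear sequence: 3 steps (4 → 6 → 8 → 11, or 1 → 3 → 9 → 11).

**Three steps most likely to fail, with fallbacks**

Step 5 (coupling). The risks are self-condensation of 9 to the symmetric acetyl dimer and base-induced exchange of the halves of the product (rottlerone change), both of which erode the unsymmetrical product. Fallback: setting out from 3 and 8 in equimolar amounts, condense them directly with 37% aqueous formaldehyde (0.5 equiv per monomer) in 1% aqueous NaOH at rt for a few minutes and acidify. This gives the statistical mixture of albaspidin AA F1, albaspidin BB F2 and the target (about 1:1:2). The target is separated on oxalic acid-treated silica or by reversed-phase chromatography, and F1 and F2 are pooled and re-equilibrated in dilute alkali to give more of it. The fallback comes back to the route at 11.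

Step 4 (Mannich base). Mannich bases of cyclic 1,3-dicarbonyl enols can lose amine during isolation and go on to the symmetric methylene-bis compound. Fallback: setting out from 3, a three-component condensation with aqueous formaldehyde and p-toluenesulfinic acid (TolSO2Na, HCO2H/H2O, rt) gives the non-basic tosylmethyl compound 2-acetyl-3,5-dihydroxy-6,6-dimethyl-4-{[(4-methylphenyl)sulfonyl]methyl}cyclohexa-2,4-dien-1-one F3. Stirred with NaOAc in EtOH at rt in the presence of 8, it expels sulfinate and comes back to the route at the methylidene trione 10, which is trapped to 11 as in step 5.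

Step 3 (gem-dimethylation of 6; step 1 shares the risk but its product 3 crystallises more readily). Mono-, 3,5-di- and trimethylated by-products may be hard to separate from the butyryl compound. Fallback: setting out from 3, remove the acetyl group by retro-Claisen hydrolysis (6 M HCl, reflux) to give filicinic acid F4. Then C-acylate F4 with 5 (AlCl3, PhNO2, 50 °C); mono-acylation is expected because the first acyl group deactivates the enol system. The fallback comes back to the route at 8.

**Further compounds**
F1 | step 5 | albaspidin AA, 2-acetyl-4-[(3-acetyl-2,6-dihydroxy-5,5-dimethyl-4-oxocyclohexa-2,6-dien-1-yl)methyl]-3,5-dihydroxy-6,6-dimethylcyclohexa-2,4-dien-1-one | CC(=O)C1=C(O)C(CC2=C(O)C(C)(C)C(=O)C(C(C)=O)=C2O)=C(O)C(C)(C)C1=O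
F2 | step 5 | albaspidin BB, 2-butanoyl-4-[(3-butanoyl-2,6-dihydroxy-5,5-dimethyl-4-oxocyclohexa-2,6-dien-1-yl)methyl]-3,5-dihydroxy-6,6-dimethylcyclohexa-2,4-dien-1-one | CCCC(=O)C1=C(O)C(CC2=C(O)C(C)(C)C(=O)C(C(=O)CCC)=C2O)=C(O)C(C)(C)C1=O
F3 | step 4 | 2-acetyl-3,5-dihydroxy-6,6-dimethyl-4-{[(4-methylphenyl)sulfonyl]methyl}cyclohexa-2,4-dien-1-one | CC(=O)C1=C(O)C(CS(=O)(=O)c2ccc(C)cc2)=C(O)C(C)(C)C1=O
F4 | step 3 | filicinic acid, 3,5-dihydroxy-6,6-dimethylcyclohexa-2,4-dien-1-one | CC1(C)C(O)=CC(O)=CC1=O
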